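**Retrosynthetic overview**

1. Target ⇐ (R)-shikonin + 3-methylbut-2-enoic acid; the side-chain alcohol is acylated last, as the plant acyltransferase does.
2. Shikonin ⇐ one ring-forming event. The quinonoid ring B closes when the hydroquinone carbon ortho to OH attacks the side-chain C-3'' aldehyde (the ring closure of 3''-oxo-geranylhydroquinone), run with C-1' already a ketone so that dehydrogenation of the leuco product gives the naphthazarin directly.
3. That (Z)-keto-enal ⇐ a 2-aryl-4-alkylfuran: oxidation to the furylquinone, then hydrative furan opening with the quinone as internal oxidant (the furan is a sacrificial ring, never a ring of the target).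
4. Aryl–furan bond ⇐ C-5 C–H borylation of a 3-substituted furan, then Suzuki coupling with bromohydroquinone (ring A is bought).
5. Stereocentre ⇐ catalytic asymmetric allylation of furan-3-carbaldehyde, allyl → prenyl by cross-metathesis; the carbinol is carried unprotected to the end.

Assumption: the target is the (R)-ester (β,β-dimethylacrylshikonin), the leuco intermediate is written as its tetraol tautomer, and 2-bromohydroquinone, B2pin2 and allyltributylstannane are taken as purchasable.

**Route**

Step 1
Reactants: 1 furan-3-carbaldehyde; 2 allyltributylstannane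
Product: 3 (R)-1-(furan-3-yl)but-3-en-1-ol
Conditions: (R)-BINOL (20 mol%), Ti(OiPr)4 (10 mol%), 4 Å MS, CH2Cl2, −20 °C, 60 h; aq. NaHCO3 work-up
Reagents that add atoms: none
Why: Keck asymmetric allylation, in which the (R)-BINOL–Ti(OiPr)4 Lewis acid exposes the Re face of the aryl aldehyde to allyl transfer from tin and so sets the (R) carbinol centre (90–96% ee is usual for furaldehydes).

Step 2
Reactants: 3 (R)-1-(furan-3-yl)but-3-en-1-ol; 4 2-methylbut-2-ene
Product: 5 (R)-1-(furan-3-yl)-4-methylpent-3-en-1-ol
Conditions: second-generation Grubbs catalyst RuCl2(=CHPh)(PCy3)(H2IMes) (3 mol%), 2-methylbut-2-ene/CH2Cl2 (1:1), 40 °C, sealed tube, 12 h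
Reagents that add atoms: none
Why: Olefin cross-metathesis, in which the terminal alkene exchanges its CH2 end for the isopropylidene end of excess 2-methylbut-2-ene (propene leaves), turning allyl into prenyl without touching the carbinol centre.

Step 3
Reactants: 5 (R)-1-(furan-3-yl)-4-methylpent-3-en-1-ol; 6 bis(pinacolato)diboron (1.2 equiv); 7 2-bromobenzene-1,4-diol
Product: 9 2-[4-[(1R)-1-hydroxy-4-methylpent-3-enyl]furan-2-yl]benzene-1,4-diol, via furyl boronate 8 (not isolated)
Conditions: [Ir(OMe)(cod)]2 (1.5 mol%), 4,4'-di-tert-butyl-2,2'-bipyridine (3 mol%), THF, 50 °C; then 7, Pd(OAc)2 (2 mol%), SPhos (4 mol%), aq. K3PO4 (4 equiv), degassed, 50 °C, argon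
Reagents that add atoms: none
Why: Sterically governed iridium-catalysed C–H borylation takes the furan α-position remote from the branched side chain (the alcohol is borylated on oxygen in passing and freed again by the aqueous base), and Suzuki–Miyaura coupling of the 2-furylboronate then forms the aryl–furan bond without touching the stereocentre.

Step 4
Reactants: 9 2-[4-[(1R)-1-hydroxy-4-methylpent-3-enyl]furan-2-yl]benzene-1,4-diol
Product: 13 (R)-shikonin [5,8-dihydroxy-2-[(1R)-1-hydroxy-4-methylpent-3-enyl]naphthalene-1,4-dione], via furylquinone 10 (not isolated), via keto-enal 11 (not isolated), via leucoshikonin 12 (not isolated)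
Conditions: Ag2O (1.5 equiv), CH2Cl2, rt, 20 min, filter; then Sc(OTf)3 (10 mol%), p-benzoquinone (1.2 equiv), MeCN–H2O (9:1), 40 °C, dark
Reagents that add atoms: water, O
Why: Proposed new method: the Lewis-acid-activated 2-furylquinone 10 is a vinylogous furfuryl cation, so water should add at furan C-5 as in the Piancatelli rearrangement and the hemiacetal should open, with the quinone acting as internal two-electron oxidant, to the (Z)-keto-enal 11 (closest known chemistry: Piancatelli- and Achmatowicz-type hydrative or oxidative opening of furans to cis-enediones), whose aldehyde carbon (C-3'' of the biosynthetic 3''-oxo-geranylhydroquinone) then closes onto the ring carbon ortho to the phenol by intramolecular Friedel–Crafts hydroxyalkylation, tautomerisation giving leuco compound 12, which p-benzoquinone dehydrogenates at once to the naphthazarin, while the existing stereocentre is not touched.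

Step 5
Reactants: 13 (R)-shikonin; 14 3-methylbut-2-enoic acid
Product: 15 (1R)-1-(5,8-dihydroxy-1,4-dioxonaphthalen-2-yl)-4-methylpent-3-enyl 3-methylbut-2-enoate (target, CNP0209621.1)
Conditions: DCC (1.5 equiv), DMAP (0.2 equiv), CH2Cl2, 0 °C → rt, dark
Reagents that add atoms: none
Why: Steglich esterification, in which the carbodiimide-activated acid acylates the side-chain alcohol with retention (the C–O bond is not broken), while the two peri-phenols, hydrogen-bonded to the quinone carbonyls, do not react.

**Compound list**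

1 | furan-3-carbaldehyde | O=Cc1ccoc1 | starting material
2 | allyltributylstannane | C=CC[Sn](CCCC)(CCCC)CCCC | starting material
3 | (R)-1-(furan-3-yl)but-3-en-1-ol | C=CC[C@@H](O)c1ccoc1 | intermediate
4 | 2-methylbut-2-ene | CC=C(C)C | starting material
5 | (R)-1-(furan-3-yl)-4-methylpent-3-en-1-ol | CC(C)=CC[C@@H](O)c1ccoc1 | intermediate
6 | bis(pinacolato)diboron | CC1(C)OB(OC1(C)C)B1OC(C)(C)C(C)(C)O1 | starting material
7 | 2-bromobenzene-1,4-diol (bromohydroquinone) | Oc1ccc(O)c(Br)c1 | starting material
8 | 4,4,5,5-tetramethyl-2-[(1R)-4-methyl-1-[5-(4,4,5,5-tetramethyl-1,3,2-dioxaborolan-2-yl)furan-3-yl]pent-3-enoxy]-1,3,2-dioxaborolane | CC(C)=CC[C@@H](OB1OC(C)(C)C(C)(C)O1)c1coc(B2OC(C)(C)C(C)(C)O2)c1 | intermediate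
9 | 2-[4-[(1R)-1-hydroxy-4-methylpent-3-enyl]furan-2-yl]benzene-1,4-diol | CC(C)=CC[C@@H](O)c1coc(-c2cc(O)ccc2O)c1 | intermediate
10 | 2-[4-[(1R)-1-hydroxy-4-methylpent-3-enyl]furan-2-yl]cyclohexa-2,5-diene-1,4-dione | CC(C)=CC[C@@H](O)c1coc(C2=CC(=O)C=CC2=O)c1 | intermediate
11 | (2Z)-4-(2,5-dihydroxyphenyl)-2-[(1R)-1-hydroxy-4-methylpent-3-enyl]-4-oxobut-2-enal | CC(C)=CC[C@@H](O)/C(C=O)=C/C(=O)c1cc(O)ccc1O | intermediate
12 | 2-[(1R)-1-hydroxy-4-methylpent-3-enyl]naphthalene-1,4,5,8-tetrol (leucoshikonin) | CC(C)=CC[C@@H](O)c1cc(O)c2c(O)ccc(O)c2c1O | intermediate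
13 | (R)-shikonin, 5,8-dihydroxy-2-[(1R)-1-hydroxy-4-methylpent-3-enyl]naphthalene-1,4-dione | CC(C)=CC[C@@H](O)C1=CC(=O)c2c(O)ccc(O)c2C1=O | intermediate
14 | 3-methylbut-2-enoic acid | CC(C)=CC(=O)O | starting material
15 | (1R)-1-(5,8-dihydroxy-1,4-dioxonaphthalen-2-yl)-4-methylpent-3-enyl 3-methylbut-2-enoate | CC(C)=CC[C@@H](OC(=O)C=C(C)C)C1=CC(=O)c2c(O)ccc(O)c2C1=O | target

**Step count and risks**

Total steps: 5. Longest linear sequence: 5 steps, from furan-3-carbaldehyde 1.

Most likely to fail, in order:

Step 4. Three things can go wrong.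
- Water may not add to furylquinone 10 under a mild Lewis acid.
- Keto-enal 11 may isomerise to its E form, whose free γ-hydroxy enone can cyclodehydrate to a furan and lose the stereocentre.
- Leuco compound 12 carries a benzylic alcohol on a very electron-rich ring and can lose water or racemise if it is not oxidised at once.

The fallback opens the furan with an external oxidant while the hydroquinone is silyl-protected. It sets out from 9. TBSCl (2.2 equiv) and imidazole in DMF at 0 °C silylate the two phenols in preference to the hindered secondary alcohol and give (1R)-1-[5-[2,5-bis(tert-butyldimethylsilyloxy)phenyl]furan-3-yl]-4-methylpent-3-en-1-ol F1. Dye-sensitised photo-oxygenation (rose bengal, O2, visible light, MeOH–CH2Cl2, −78 °C, then Me2S) opens the furan, which takes up singlet oxygen much faster than the trisubstituted alkene, to (2Z)-4-[2,5-bis(tert-butyldimethylsilyloxy)phenyl]-2-[(1R)-1-hydroxy-4-methylpent-3-enyl]-4-oxobut-2-enal F2. Buffered fluoride (TBAF/AcOH, THF, 0 °C) with p-benzoquinone present frees the hydroquinone. The fallback comes back to the route at 11, which closes to 12 and is dehydrogenated to 13 as in step 4.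

Step 3. The 2-furylboronate may protodeboronate, and the free, electron-rich bromohydroquinone is a slow, air-sensitive coupling partner. The fallback forms the aryl–furan bond without boron or palladium. It sets out from 5: Friedel–Crafts-type conjugate addition of the furan to p-benzoquinone (1 equiv, In(OTf)3 5 mol%, MeCN, 0 °C) gives the furyl hydroquinone and comes back to the route at 9. If part of the attack goes to the furan carbon next to the side chain, the product is the regioisomer 2-[3-[(1R)-1-hydroxy-4-methylpent-3-enyl]furan-2-yl]benzene-1,4-diol F3. It need not be removed. Under the conditions of step 4 it gives 2-[3-[(1R)-1-hydroxy-4-methylpent-3-enyl]furan-2-yl]cyclohexa-2,5-diene-1,4-dione F4 and then (2Z)-4-(2,5-dihydroxyphenyl)-3-[(1R)-1-hydroxy-4-methylpent-3-enyl]-4-oxobut-2-enal F5. F5 closes to the same leuco compound 12, because the two quinone carbonyl carbons of the naphthazarin are equivalent.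

Step 1. The whole route inherits its ee from this step, and a coordinating heteroaryl aldehyde can give a lower ee than benzaldehyde. The fallback sets the centre by reagent-controlled ketone reduction instead. It sets out from 5 of insufficient ee: Dess–Martin periodinane (NaHCO3, CH2Cl2, 0 °C) gives 1-(furan-3-yl)-4-methylpent-3-en-1-one F6. Reduction with (+)-B-chlorodiisopinocampheylborane (THF, −25 °C), which delivers hydride to aryl alkyl ketones to give the (R)-carbinol, comes back to the route at 5.

Further compounds
F1 | step 4 | (1R)-1-[5-[2,5-bis(tert-butyldimethylsilyloxy)phenyl]furan-3-yl]-4-methylpent-3-en-1-ol | CC(C)=CC[C@@H](O)c1coc(-c2cc(O[Si](C)(C)C(C)(C)C)ccc2O[Si](C)(C)C(C)(C)C)c1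
F2 | step 4 | (2Z)-4-[2,5-bis(tert-butyldimethylsilyloxy)phenyl]-2-[(1R)-1-hydroxy-4-methylpent-3-enyl]-4-oxobut-2-enal | CC(C)=CC[C@@H](O)/C(C=O)=C/C(=O)c1cc(O[Si](C)(C)C(C)(C)C)ccc1O[Si](C)(C)C(C)(C)C
F3 | step 3 | 2-[3-[(1R)-1-hydroxy-4-methylpent-3-enyl]furan-2-yl]benzene-1,4-diol | CC(C)=CC[C@@H](O)c1ccoc1-c1cc(O)ccc1O
F4 | step 3 | 2-[3-[(1R)-1-hydroxy-4-methylpent-3-enyl]furan-2-yl]cyclohexa-2,5-diene-1,4-dione | CC(C)=CC[C@@H](O)c1ccoc1C1=CC(=O)C=CC1=O
F5 | step 3 | (2Z)-4-(2,5-dihydroxyphenyl)-3-[(1R)-1-hydroxy-4-methylpent-3-enyl]-4-oxobut-2-enal | CC(C)=CC[C@@H](O)/C(=C/C=O)C(=O)c1cc(O)ccc1O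
F6 | step 1 | 1-(furan-3-yl)-4-methylpent-3-en-1-one | CC(C)=CCC(=O)c1ccoc1
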